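**Strategy.** Ring A is disconnected at C2–C3 by an intramolecular aldol addition. The step exploits the 1,3-relationship in ring A between the C2 carbinol and C4: once C4 is taken back to a ketone, C3 is the methyl carbon of an acetyl group on C5 and C2 the aldehyde carbon of a 2-oxoethyl arm on C10. One ozonolysis unveils both arms from the isopropenyl and allyl groups of a 6-allyl-6-methyl derivative of (R)-carvone, whose ring becomes ring B. The aldol closes the trans-decalin and sets the equatorial 2α-hydroxyl in one operation. The C4 ketone is later homologated and methylated to the quaternary centre, and ring B is completed by side-chain addition, allylic hydrogenolysis and epoxide isomerization.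

Key step: step 4

Remark: locants are those of the labdane skeleton of the target (C1–C10 decalin, C11–C16 side chain, C17 on C8, C18 = 4α-methyl, C19 = 4β-CH2O, C20 = methyl on C10; α is the face opposite C20); (R)-carvone, but-2-yn-1-ol and all reagents are taken to be commercial.

**Route**

Step 1
Reactants: 1 (R)-carvone
Product: 2 6-methylcarvone (both C6 epimers)
Conditions: LiN(i-Pr)2, THF, −78 °C; MeI, −78 → 0 °C
Reagents that add atoms: iodomethane (CI)
Why: Kinetic α′-deprotonation of the enone and SN2 methylation of the dienolate (enolate alkylation); the epimer mixture does not matter because this carbon is re-enolized in step 2.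

Step 2
Reactants: 2 6-methylcarvone
Product: 3 (5S,6S)-6-allyl-2,6-dimethyl-5-isopropenylcyclohex-2-en-1-one
Conditions: LiN(i-Pr)2, THF, −78 °C; allyl bromide, DMPU, −78 → 0 °C
Reagents that add atoms: allyl bromide (C=CCBr)
Why: Second enolate alkylation at the same carbon; allyl bromide should approach the dienolate anti to the adjacent isopropenyl group, setting the future C10 with allyl trans and methyl cis to isopropenyl.

Step 3
Reactants: 3 (5S,6S)-6-allyl-2,6-dimethyl-5-isopropenylcyclohex-2-en-1-one
Product: 5 2-[(1S,6R)-6-acetyl-1,3-dimethyl-2-oxocyclohex-3-en-1-yl]acetaldehyde, via bis-ozonide 4 (not isolated)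
Conditions: O3, CH2Cl2, −78 °C (Sudan Red 7B end point); PPh3, −78 °C → rt
Reagents that add atoms: ozone (O=[O+][O-])
Why: Ozonolysis with reductive work-up cleaves the two electron-rich terminal olefins (isopropenyl to acetyl, allyl to 2-oxoethyl), while the electron-poor enone olefin reacts much more slowly and should survive when ozone is dosed to the indicator end point.

Step 4
Reactants: 5 2-[(1S,6R)-6-acetyl-1,3-dimethyl-2-oxocyclohex-3-en-1-yl]acetaldehyde
Product: 6 2α-hydroxy-11,12,13,14,15,16,18,19-octanorlabd-7-ene-4,9-dione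
Conditions: K2CO3 (0.3 equiv), MeOH, 0 °C; then aq. NH4Cl
Reagents that add atoms: none
Why: Carbonate in methanol reversibly generates the enolate of the methyl ketone at C3, which adds to the C2 aldehyde carbonyl, and protonation of the aldolate gives the β-hydroxy ketone. The closest known reaction type is the intramolecular aldol addition that closes the second ring in Robinson-type annulations of keto aldehydes. Ring A closes in the 6-(enolendo)-exo-trig mode through a chair, and the ring fusion is trans because the acetyl and 2-oxoethyl arms are already trans-diequatorial on ring B. The only new stereocentre, C2, is controlled by that chair and by the reversibility of the addition: the oxygen takes the equatorial 2α position because the axial one would be 1,3-diaxial to the C10 methyl. The step needs chemoselectivity among three carbonyl groups, and the substrate secures it: C10 is quaternary so the ring-B enone has no α′-hydrogen, the aldehyde enolate could only close a four-membered ring onto C4, and the aldehyde is far more electrophilic than the hindered conjugated C9 ketone. Mild base at 0 °C should keep the ketol from losing water and C5 from epimerizing.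

Step 5
Reactants: 6 2α-hydroxy-11,12,13,14,15,16,18,19-octanorlabd-7-ene-4,9-dione
Product: 7 2α-(triisopropylsilyloxy)-11,12,13,14,15,16,18,19-octanorlabd-7-ene-4,9-dione
Conditions: i-Pr3SiOTf, 2,6-lutidine, CH2Cl2, −78 → 0 °C
Reagents that add atoms: triisopropylsilyl triflate (CC(C)[Si](OS(=O)(=O)C(F)(F)F)(C(C)C)C(C)C)
Why: Silyl triflate silylation of the secondary alcohol under weakly basic conditions avoids retro-aldol and β-elimination, and the triisopropylsilyl ether is chosen to survive the later acid steps and the selective removal of primary tert-butyldimethylsilyl ethers.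

Step 6
Reactants: 7 2α-(triisopropylsilyloxy)-11,12,13,14,15,16,18,19-octanorlabd-7-ene-4,9-dione
Product: 9 9-oxo-2α-(triisopropylsilyloxy)-11,12,13,14,15,16,18-heptanorlabd-7-en-19-al (both C4 epimers), via enol ether 8 (not isolated)
Conditions: Ph3P(CH2OCH3)Cl, KN(SiMe3)2, THF, 0 °C → rt; then 2 M aq. HCl, THF, rt
Reagents that add atoms: (methoxymethyl)triphenylphosphonium chloride (COC[P+](c1ccccc1)(c1ccccc1)c1ccccc1.[Cl-]); water (O)
Why: Wittig methoxymethylenation should take only the saturated C4 ketone, because the C9 carbonyl is conjugated and flanked by the quaternary C10 and the C8 methyl, and acid hydrolysis of the enol ether gives the one-carbon-homologated aldehyde (C19), whose C4 configuration is immaterial since C4 is enolized in step 7.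

Step 7
Reactants: 9 9-oxo-2α-(triisopropylsilyloxy)-11,12,13,14,15,16,18-heptanorlabd-7-en-19-al
Product: 10 9-oxo-2α-(triisopropylsilyloxy)-11,12,13,14,15,16-hexanorlabd-7-en-19-al (4α-CH3 and 4β-CHO)
Conditions: MeI (5 equiv), KOt-Bu (1.1 equiv), THF/t-BuOH, 0 °C
Reagents that add atoms: iodomethane (CI)
Why: C-Methylation of the exocyclic aldehyde enolate; iodomethane should approach from the equatorial α face, away from the axial C10 methyl, giving the 4α-methyl 4β-formyl arrangement that is usual for C4 enolates of 10-methyl-trans-decalins.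

Step 8
Reactants: 10 9-oxo-2α-(triisopropylsilyloxy)-11,12,13,14,15,16-hexanorlabd-7-en-19-al
Product: 11 19-hydroxy-2α-(triisopropylsilyloxy)-11,12,13,14,15,16-hexanorlabd-7-en-9-one
Conditions: NaBH4, MeOH/CH2Cl2, −40 °C
Reagents that add atoms: none
Why: Chemoselective hydride reduction of the aldehyde; the conjugated C9 ketone, shielded by C10 and the C8 methyl, should remain untouched at low temperature.

Step 9
Reactants: 11 19-hydroxy-2α-(triisopropylsilyloxy)-11,12,13,14,15,16-hexanorlabd-7-en-9-one
Product: 12 19-(tert-butyldimethylsilyloxy)-2α-(triisopropylsilyloxy)-11,12,13,14,15,16-hexanorlabd-7-en-9-one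
Conditions: t-BuMe2SiCl, imidazole, DMF, rt
Reagents that add atoms: tert-butyldimethylsilyl chloride (CC(C)(C)[Si](C)(C)Cl)
Why: Standard silylation of the primary alcohol, so that no ester is present in the base-mediated step 17 and C19 can be unmasked together with C15 in step 18.

Step 10
Reactants: 13 but-2-yn-1-ol
Product: 15 (Z)-3-iodobut-2-en-1-ol, via alkenylalanate 14 (not isolated)
Conditions: NaAlH2(OCH2CH2OCH3)2, THF, 0 °C → rt; I2, THF, −78 → 0 °C
Reagents that add atoms: iodine (II)
Why: Alkoxide-directed trans-hydroalumination of the propargylic alcohol places aluminium on C3 in a five-membered alanate, and iodinolysis of the C–Al bond with retention gives the vinyl iodide with iodine cis to CH2OH.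

Step 11
Reactants: 15 (Z)-3-iodobut-2-en-1-ol
Product: 16 (Z)-tert-butyl[(3-iodobut-2-en-1-yl)oxy]dimethylsilane
Conditions: t-BuMe2SiCl, imidazole, CH2Cl2, 0 °C → rt
Reagents that add atoms: tert-butyldimethylsilyl chloride (CC(C)(C)[Si](C)(C)Cl)
Why: Standard silylation gives an allylic ether that tolerates the organolithium chemistry and is not a leaving group in the palladium step.

Step 12
Reactants: 16 (Z)-tert-butyl[(3-iodobut-2-en-1-yl)oxy]dimethylsilane
Product: 18 (Z)-5-(tert-butyldimethylsilyloxy)-3-methylpent-3-en-1-ol, via alkenyllithium 17 (not isolated)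
Conditions: t-BuLi (2.1 equiv), Et2O, −78 °C; ethylene oxide, −78 → 0 °C
Reagents that add atoms: ethylene oxide (C1CO1)
Why: Iodine–lithium exchange proceeds with retention of olefin geometry and the alkenyllithium opens oxirane, adding C11–C12 cis to the CH2O group.

Step 13
Reactants: 18 (Z)-5-(tert-butyldimethylsilyloxy)-3-methylpent-3-en-1-ol
Product: 19 (Z)-tert-butyl[(5-iodo-3-methylpent-2-en-1-yl)oxy]dimethylsilane
Conditions: I2, PPh3, imidazole, CH2Cl2, 0 °C
Reagents that add atoms: iodine (II)
Why: Appel-type iodination converts the primary alcohol to the iodide by SN2 under neutral conditions that leave the Z-olefin and the silyl ether untouched.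

Step 14
Reactants: 19 (Z)-tert-butyl[(5-iodo-3-methylpent-2-en-1-yl)oxy]dimethylsilane; 12 19-(tert-butyldimethylsilyloxy)-2α-(triisopropylsilyloxy)-11,12,13,14,15,16-hexanorlabd-7-en-9-one
Product: 22 9β-acetoxy-15,19-bis(tert-butyldimethylsilyloxy)-2α-(triisopropylsilyloxy)-9-epi-labda-7,13Z-diene (side chain 9α), via alkyllithium 20 (not isolated), via lithium alkoxide 21 (not isolated)
Conditions: 19, t-BuLi (2.1 equiv), Et2O, −78 °C; then 12, THF, −78 → 0 °C; then Ac2O, 0 °C → rt
Reagents that add atoms: acetic anhydride (CC(=O)OC(C)=O)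
Why: Iodine–lithium exchange gives the primary alkyllithium, which should add 1,2 to the enone carbonyl from the α face, anti to the axial C10 methyl on the adjacent carbon, so that the tertiary alkoxide is β and is trapped in situ as the allylic acetate.

Step 15
Reactants: 22 9β-acetoxy-15,19-bis(tert-butyldimethylsilyloxy)-2α-(triisopropylsilyloxy)-9-epi-labda-7,13Z-diene
Product: 23 15,19-bis(tert-butyldimethylsilyloxy)-2α-(triisopropylsilyloxy)labda-7,13Z-diene (9α-H)
Conditions: Pd(OAc)2 (5 mol %), n-Bu3P (10 mol %), HCO2H, Et3N, THF, 60 °C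
Reagents that add atoms: none
Why: Tsuji–Mandai formate hydrogenolysis: zerovalent palladium ionizes the allylic acetate with inversion and the palladium hydride formed from formate delivers hydride to the more substituted allyl terminus C9 from the palladium (α) face, which should give 9α-H with the side chain β and keep the olefin at C7–C8.

Step 16
Reactants: 23 15,19-bis(tert-butyldimethylsilyloxy)-2α-(triisopropylsilyloxy)labda-7,13Z-diene
Product: 24 7α,8α-epoxy-15,19-bis(tert-butyldimethylsilyloxy)-2α-(triisopropylsilyloxy)labd-13Z-ene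
Conditions: m-CPBA (1.05 equiv), NaHCO3, CH2Cl2, −20 °C
Reagents that add atoms: 3-chloroperbenzoic acid (OOC(=O)c1cccc(Cl)c1)
Why: Prilezhaev epoxidation; the ring olefin is more electron-rich than the side-chain olefin, which carries an inductively withdrawing allylic silyloxy group, and the peracid should attack the α face, opposite the C10 methyl and the C9 side chain.

Step 17
Reactants: 24 7α,8α-epoxy-15,19-bis(tert-butyldimethylsilyloxy)-2α-(triisopropylsilyloxy)labd-13Z-ene
Product: 25 15,19-bis(tert-butyldimethylsilyloxy)-2α-(triisopropylsilyloxy)labda-8(17),13Z-dien-7α-ol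
Conditions: Et2AlCl and lithium 2,2,6,6-tetramethylpiperidide (4 equiv each, premixed), toluene, 0 °C → rt
Reagents that add atoms: none
Why: Aluminium amide-mediated isomerization of an epoxide to an allylic alcohol: aluminium binds the epoxide oxygen and the amide removes a syn β-hydrogen from the least hindered site, the C17 methyl, in a concerted syn-elimination that opens the C8–O bond, keeps the 7α C–O bond and generates no radical or cation that the side-chain olefin could trap.

Step 18
Reactants: 25 15,19-bis(tert-butyldimethylsilyloxy)-2α-(triisopropylsilyloxy)labda-8(17),13Z-dien-7α-ol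
Product: 26 2α-(triisopropylsilyloxy)labda-8(17),13Z-diene-7α,15,19-triol
Conditions: camphorsulfonic acid (0.2 equiv), MeOH/CH2Cl2, 0 °C → rt
Reagents that add atoms: none
Why: Acid-catalysed methanolysis should remove the two primary tert-butyldimethylsilyl ethers much faster than the hindered secondary triisopropylsilyl ether at C2 (selective desilylation).

Step 19
Reactants: 26 2α-(triisopropylsilyloxy)labda-8(17),13Z-diene-7α,15,19-triol
Product: 27 7α,15,19-triacetoxy-2α-(triisopropylsilyloxy)labda-8(17),13Z-diene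
Conditions: Ac2O, pyridine, DMAP (cat.), CH2Cl2, rt
Reagents that add atoms: acetic anhydride (CC(=O)OC(C)=O)
Why: DMAP-catalysed acylation esterifies the primary C15 and C19 hydroxyls and the axial allylic C7 hydroxyl while the C2 oxygen stays masked.

Step 20
Reactants: 27 7α,15,19-triacetoxy-2α-(triisopropylsilyloxy)labda-8(17),13Z-diene
Product: 28 7α,15,19-triacetoxylabda-8(17),13Z-dien-2α-ol (target)
Conditions: HF·pyridine, THF, 0 °C → rt
Reagents that add atoms: none
Why: Fluoride cleaves the remaining silyl ether under mildly acidic, non-nucleophilic conditions that should leave the three acetates and the allylic system intact.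

**Compound list**

1 | (R)-carvone, (5R)-2-methyl-5-(prop-1-en-2-yl)cyclohex-2-en-1-one | CC1=CC[C@@H](C(C)=C)CC1=O | starting material
2 | 6-methylcarvone, (5R)-2,6-dimethyl-5-(prop-1-en-2-yl)cyclohex-2-en-1-one, both C6 epimers | CC1=CC[C@@H](C(C)=C)C(C)C1=O | intermediate
3 | (5S,6S)-2,6-dimethyl-5-(prop-1-en-2-yl)-6-(prop-2-en-1-yl)cyclohex-2-en-1-one (allyl trans to isopropenyl) | CC1=CC[C@@H](C(C)=C)[C@](C)(CC=C)C1=O | intermediate
4 | bis(1,2,4-trioxolane) from both terminal olefins of 3 (trioxolane carbons unassigned) | CC1=CC[C@@H](C2(C)OCOO2)[C@](C)(CC2OCOO2)C1=O | intermediate (not isolated)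
5 | 2-[(1S,6R)-6-acetyl-1,3-dimethyl-2-oxocyclohex-3-en-1-yl]acetaldehyde (acetyl trans to the 2-oxoethyl arm) | CC1=CC[C@@H](C(C)=O)[C@](C)(CC=O)C1=O | intermediate
6 | 2α-hydroxy-11,12,13,14,15,16,18,19-octanorlabd-7-ene-4,9-dione (5α-H, 10β-CH3) | CC1=CC[C@H]2C(=O)C[C@H](O)C[C@]2(C)C1=O | intermediate
7 | 2α-(triisopropylsilyloxy)-11,12,13,14,15,16,18,19-octanorlabd-7-ene-4,9-dione | CC1=CC[C@H]2C(=O)C[C@H](O[Si](C(C)C)(C(C)C)C(C)C)C[C@]2(C)C1=O | intermediate
8 | 19-methoxy-2α-(triisopropylsilyloxy)-11,12,13,14,15,16,18-heptanorlabda-4(19),7-dien-9-one (E/Z mixture) | CC1=CC[C@H]2C(=COC)C[C@H](O[Si](C(C)C)(C(C)C)C(C)C)C[C@]2(C)C1=O | intermediate (not isolated)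
9 | 9-oxo-2α-(triisopropylsilyloxy)-11,12,13,14,15,16,18-heptanorlabd-7-en-19-al (both C4 epimers) | CC1=CC[C@H]2C(C=O)C[C@H](O[Si](C(C)C)(C(C)C)C(C)C)C[C@]2(C)C1=O | intermediate
10 | 9-oxo-2α-(triisopropylsilyloxy)-11,12,13,14,15,16-hexanorlabd-7-en-19-al (4α-CH3, 4β-CHO) | CC1=CC[C@H]2[C@@](C)(C=O)C[C@H](O[Si](C(C)C)(C(C)C)C(C)C)C[C@]2(C)C1=O | intermediate
11 | 19-hydroxy-2α-(triisopropylsilyloxy)-11,12,13,14,15,16-hexanorlabd-7-en-9-one | CC1=CC[C@H]2[C@@](C)(CO)C[C@H](O[Si](C(C)C)(C(C)C)C(C)C)C[C@]2(C)C1=O | intermediate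
12 | 19-(tert-butyldimethylsilyloxy)-2α-(triisopropylsilyloxy)-11,12,13,14,15,16-hexanorlabd-7-en-9-one | CC1=CC[C@H]2[C@@](C)(CO[Si](C)(C)C(C)(C)C)C[C@H](O[Si](C(C)C)(C(C)C)C(C)C)C[C@]2(C)C1=O | intermediate
13 | but-2-yn-1-ol | CC#CCO | starting material
14 | sodium 2,2-bis(2-methoxyethoxy)-3-methyl-2,5-dihydro-1,2-oxaaluminol-2-uide (cyclic alkenylalanate) | CC1=CCO[Al-]1(OCCOC)OCCOC.[Na+] | intermediate (not isolated)
15 | (Z)-3-iodobut-2-en-1-ol | I/C(C)=C\CO | intermediate
16 | (Z)-tert-butyl[(3-iodobut-2-en-1-yl)oxy]dimethylsilane | I/C(C)=C\CO[Si](C)(C)C(C)(C)C | intermediate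
17 | [4-(tert-butyldimethylsilyloxy)but-2-en-2-yl]lithium (lithium cis to CH2O) | [Li]/C(C)=C\CO[Si](C)(C)C(C)(C)C | intermediate (not isolated)
18 | (Z)-5-(tert-butyldimethylsilyloxy)-3-methylpent-3-en-1-ol | OCC/C(C)=C\CO[Si](C)(C)C(C)(C)C | intermediate
19 | (Z)-tert-butyl[(5-iodo-3-methylpent-2-en-1-yl)oxy]dimethylsilane | ICC/C(C)=C\CO[Si](C)(C)C(C)(C)C | intermediate
20 | (Z)-[5-(tert-butyldimethylsilyloxy)-3-methylpent-3-en-1-yl]lithium | [Li]CC/C(C)=C\CO[Si](C)(C)C(C)(C)C | intermediate (not isolated)
21 | lithium 15,19-bis(tert-butyldimethylsilyloxy)-2α-(triisopropylsilyloxy)-9-epi-labda-7,13Z-dien-9β-olate (side chain 9α) | CC1=CC[C@H]2[C@@](C)(CO[Si](C)(C)C(C)(C)C)C[C@H](O[Si](C(C)C)(C(C)C)C(C)C)C[C@]2(C)[C@]1(O[Li])CC/C(C)=C\CO[Si](C)(C)C(C)(C)C | intermediate (not isolated)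
22 | 9β-acetoxy-15,19-bis(tert-butyldimethylsilyloxy)-2α-(triisopropylsilyloxy)-9-epi-labda-7,13Z-diene (side chain 9α) | CC1=CC[C@H]2[C@@](C)(CO[Si](C)(C)C(C)(C)C)C[C@H](O[Si](C(C)C)(C(C)C)C(C)C)C[C@]2(C)[C@]1(OC(C)=O)CC/C(C)=C\CO[Si](C)(C)C(C)(C)C | intermediate
23 | 15,19-bis(tert-butyldimethylsilyloxy)-2α-(triisopropylsilyloxy)labda-7,13Z-diene (9α-H) | CC1=CC[C@H]2[C@@](C)(CO[Si](C)(C)C(C)(C)C)C[C@H](O[Si](C(C)C)(C(C)C)C(C)C)C[C@]2(C)[C@H]1CC/C(C)=C\CO[Si](C)(C)C(C)(C)C | intermediate
24 | 7α,8α-epoxy-15,19-bis(tert-butyldimethylsilyloxy)-2α-(triisopropylsilyloxy)labd-13Z-ene | C[C@@]12O[C@@H]1C[C@H]3[C@@](C)(CO[Si](C)(C)C(C)(C)C)C[C@H](O[Si](C(C)C)(C(C)C)C(C)C)C[C@]3(C)[C@H]2CC/C(C)=C\CO[Si](C)(C)C(C)(C)C | intermediate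
25 | 15,19-bis(tert-butyldimethylsilyloxy)-2α-(triisopropylsilyloxy)labda-8(17),13Z-dien-7α-ol | C=C1[C@H](O)C[C@H]2[C@@](C)(CO[Si](C)(C)C(C)(C)C)C[C@H](O[Si](C(C)C)(C(C)C)C(C)C)C[C@]2(C)[C@H]1CC/C(C)=C\CO[Si](C)(C)C(C)(C)C | intermediate
26 | 2α-(triisopropylsilyloxy)labda-8(17),13Z-diene-7α,15,19-triol | C=C1[C@H](O)C[C@H]2[C@@](C)(CO)C[C@H](O[Si](C(C)C)(C(C)C)C(C)C)C[C@]2(C)[C@H]1CC/C(C)=C\CO | intermediate
27 | 7α,15,19-triacetoxy-2α-(triisopropylsilyloxy)labda-8(17),13Z-diene | C=C1[C@H](OC(C)=O)C[C@H]2[C@@](C)(COC(C)=O)C[C@H](O[Si](C(C)C)(C(C)C)C(C)C)C[C@]2(C)[C@H]1CC/C(C)=C\COC(C)=O | intermediate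
28 | 7α,15,19-triacetoxylabda-8(17),13Z-dien-2α-ol | C=C1[C@H](OC(C)=O)C[C@H]2[C@@](C)(COC(C)=O)C[C@H](O)C[C@]2(C)[C@H]1CC/C(C)=C\COC(C)=O | target

**Totals and risks**

Total step count: 20. Longest linear sequence: 16 steps (steps 1–9 and 14–20, from (R)-carvone).

Steps most likely to fail:

Step 15 (formate hydrogenolysis). What may go wrong: slow ionization of the hindered tertiary acetate, hydride delivery to the less substituted terminus C7 (giving the tetrasubstituted 8-ene), β-hydride elimination to dienes, or loss of control at C9 if the addition in step 14 is not face-selective. Fallback: setting out from 12, the alkyllithium 20 is added as in step 14 but the alkoxide is quenched with aqueous NH4Cl to give the tertiary allylic alcohol F1. Oxidative 1,3-transposition with pyridinium chlorochromate, C5H5NH[CrO3Cl] (CH2Cl2, rt), should give the transposed enone F2 (C7 ketone, 8-ene). Luche reduction (NaBH4, CeCl3·7H2O, MeOH, −20 °C) should give the equatorial 7β-allylic alcohol F3. Reductive allylic transposition (2-nitrobenzenesulfonylhydrazide, PPh3, diethyl azodicarboxylate, THF, −30 °C → rt) inverts C7 in the Mitsunobu step; the 7α-monoalkyl diazene then loses N2 with suprafacial delivery of hydrogen to C9 on the α face, which returns the route at 23. In this variant C9 is set by the C7 alcohol and no longer by the face of the organolithium addition.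

Step 4 (aldol). What may go wrong: loss of water from the ketol to the conjugated enone, or base-induced epimerization at C5 before or after ring closure, leading to cis-fused material. Fallback: setting out from 5, the aldol is driven on purpose to the condensation product, enedione F4 (p-TsOH, benzene, reflux with water removal). Nucleophilic epoxidation (H2O2, NaOH, MeOH, 0 °C) should take the less substituted ring-A enone from the α face, away from the C10 methyl, to give epoxy ketone F5. Reductive opening of the Cα–O bond with NaSePh (from PhSeSePh and NaBH4, EtOH, AcOH, 0 °C) should give the 2α-hydroxy ketone and returns the route at 6.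

Step 16 (epoxidation). What may go wrong: competing epoxidation of the side-chain olefin (poor site selectivity) or partial attack on the β face. Fallback: setting out from 23, a Schenck ene reaction with singlet oxygen (O2, tetraphenylporphyrin, hν, CH2Cl2, −20 °C) is used; the side-chain olefin with its allylic silyloxy group should be much less reactive. Oxygen should add to C7 on the α face with hydrogen abstraction from the C17 methyl to give allylic hydroperoxide F6. Reduction with PPh3 gives the allylic alcohol and returns the route at 25, bypassing 24 and step 17.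

Further compounds
F1 | step 15 | 15,19-bis(tert-butyldimethylsilyloxy)-2α-(triisopropylsilyloxy)-9-epi-labda-7,13Z-dien-9β-ol | CC1=CC[C@H]2[C@@](C)(CO[Si](C)(C)C(C)(C)C)C[C@H](O[Si](C(C)C)(C(C)C)C(C)C)C[C@]2(C)[C@]1(O)CC/C(C)=C\CO[Si](C)(C)C(C)(C)C
F2 | step 15 | 15,19-bis(tert-butyldimethylsilyloxy)-2α-(triisopropylsilyloxy)labda-8,13Z-dien-7-one | CC1=C(CC/C(C)=C\CO[Si](C)(C)C(C)(C)C)[C@@]2(C)C[C@@H](O[Si](C(C)C)(C(C)C)C(C)C)C[C@](C)(CO[Si](C)(C)C(C)(C)C)[C@@H]2CC1=O
F3 | step 15 | 15,19-bis(tert-butyldimethylsilyloxy)-2α-(triisopropylsilyloxy)labda-8,13Z-dien-7β-ol | CC1=C(CC/C(C)=C\CO[Si](C)(C)C(C)(C)C)[C@@]2(C)C[C@@H](O[Si](C(C)C)(C(C)C)C(C)C)C[C@](C)(CO[Si](C)(C)C(C)(C)C)[C@@H]2C[C@@H]1O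
F4 | step 4 | 11,12,13,14,15,16,18,19-octanorlabda-2,7-diene-4,9-dione | CC1=CC[C@H]2C(=O)C=CC[C@]2(C)C1=O
F5 | step 4 | 2α,3α-epoxy-11,12,13,14,15,16,18,19-octanorlabd-7-ene-4,9-dione | CC1=CC[C@H]2C(=O)[C@@H]3O[C@@H]3C[C@]2(C)C1=O
F6 | step 16 | 7α-hydroperoxy-15,19-bis(tert-butyldimethylsilyloxy)-2α-(triisopropylsilyloxy)labda-8(17),13Z-diene | C=C1[C@H](OO)C[C@H]2[C@@](C)(CO[Si](C)(C)C(C)(C)C)C[C@H](O[Si](C(C)C)(C(C)C)C(C)C)C[C@]2(C)[C@H]1CC/C(C)=C\CO[Si](C)(C)C(C)(C)C
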